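## Structural features

The target 17 is a 2,3-dihydro-1-benzofuran: benzene ring A fused to the five-membered oxygen heterocycle ring B (O1, C2, C3, C3a, C7a). C2 carries a methyl acrylate unit bound through its alpha carbon, C3 carries an acetate, and C5 of ring A, para to O1, carries a 1-(angeloyloxy)ethyl chain. C2 and C3 are neighbouring stereocentres, both S, which places the acrylate and the acetoxy group on the same face of ring B. The third stereocentre (S) lies in the side chain, far from ring B, and has to be set on its own. Three groups are fragile:
- the C3 acetate is benzylic and anti to H2, so acid (ionisation assisted by O1) or strong base (anti elimination) turns ring B into an aromatic benzofuran;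
- the acrylate alpha carbon is beta to O1, so any enolate or conjugate adduct at that carbon can expel O1 as a phenoxide;
- the (Z)-angelate isomerises easily to the (E)-tiglate.

The real difficulty is to join the acrylate alpha carbon to C2 cis to the C3 oxygen, in one enantiomeric series, without holding a long-lived carbanion beta to O1. The feature used is that C2 is an ether carbon with an activated C–H bond standing 1,5 to the alpha carbon of any ester placed on the C3 oxygen. A carbene at that alpha carbon can insert into the C2–H bond on the face of the C3 oxygen, and the lactone so closed (O–C3, carbonyl carbon, alpha carbon, C2) can only be cis-fused to ring B, so C3 dictates C2.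

## Logic of the disconnections

17 to 14 and 15 (through 16). The acyl carbon–oxygen bond of the side-chain ester is cut. The angelate is the group most prone to isomerise and could not survive hydroxide, so it goes on last. The gain is the loss of the trisubstituted Z-alkene. The forward step must transfer the acyl group without Z to E isomerisation, without strong base and with the carbinol C–O bond intact.

14 to 13. The carbinol C–H bond is cut, returning the aryl methyl ketone. A remote stereocentre is best set by a catalyst, and the acetyl group is useful earlier as an electron-withdrawing group on ring A. One stereocentre disappears. The forward reduction needs reagent control of the hydride face and must leave the acrylate, the methyl ester and the acetate alone.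

13 to 10 (through 12 and 11). The O3–acetyl bond and the O–CH3 bond of the ester are cut, and the carboxyl carbon is joined to O3. The two cis substituents become one ring, so the relative configuration becomes a ring-fusion constraint. The forward step must open a five-membered lactone against its equilibrium and without conjugate addition to the methylene group. This calls for an irreversible saponification, alkylation of the carboxylate and immediate acetylation.

10 to 9. The C=CH2 bond is cut in the olefination sense, leaving a phosphoryl group on the alpha carbon. That group is the second acceptor that makes the diazo ester accessible, and it is the handle for the methylene group. The Michael acceptor disappears. The forward step forms a carbanion beta to O1, so capture by formaldehyde must be faster than loss of the aryloxide.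

9 to 8. The skeletal bond between C2 and the alpha carbon is cut, which opens the lactone and removes the C2 stereocentre. What remains is an ester of a single-stereocentre alcohol. The forward step must select the C2–H bond cis to the ester oxygen over every other carbene pathway.

8 to 7, then 7 to 5 and 6. The C=N2 bond is cut (diazo transfer), then the ester bond between O3 and the acyl carbon. The tether is reduced to the simple acid 6 and the alcohol 5. The forward steps must acylate at oxygen without ionising the benzylic C3–O bond and use only mild base.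

5 to 2 and 3 (through 4). The bond between C5 and the acetyl carbon is cut. The acetyl group cannot be present when the ring ketone is reduced, because two aryl ketones could not be told apart, so a bromide holds its place. The forward coupling must tolerate a free benzylic alcohol, and the enol ether must be hydrolysed under mild acid.

2 to 1. The C3–H bond is cut, returning an achiral ketone. All configuration in ring B derives from this reduction, so it needs high enantioselectivity.

## Other disconnections considered

Alternative 1: Three bonds of ring A are cut (C3a–C7a, C4–C5 and C6–C7), so that the benzene ring and ring B arise together from three alkynes. In the forward step [Rh(cod)2]BF4 with BINAP would join the ynol-ether diyne A2 with but-3-yn-2-one A3 to give A1.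
- In its favour: the acetyl group arrives with A3, the C2 and C3 centres and the C3 acetate are already in A2 and are not touched, and ring construction involves no carbanion beta to O1.
- Against it here: the orientation of A3 (acetyl at C5 and not C6) rests only on steric steering by the silyl group. The ynol ether of A2 is labile. A2, with two stereocentres and two different alkynes, needs a long synthesis of its own. After the key step the C7 silyl group must be removed under conditions that threaten the benzylic acetate, and the allylic silyl ether must be raised three oxidation levels to the methyl ester. The chiral ligand has no stereocentre to set.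
- Comparison: on structure it builds ring A, which the chosen plan buys. On mechanism a metallacycle assembly replaces a carbene insertion, with comparable uncertainty in regiocontrol. On step economy it is clearly longer.
- It is the better plan on one point: the C3 acetate is carried from the start, so no lactone has to be opened.

Alternative 2: The C2–C3 bond is cut. In the forward step a chiral BINOL-derived phosphoric acid would catalyse addition of the gamma carbon of the allylboronate A5 to its own ortho aldehyde, giving A4 with transposition of the double bond into the acrylate.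
- In its favour: A4 is the same compound as 12 of the chosen route, reached without the lactone detour. Both ring-B stereocentres and the methylene group are formed in one step. A closed chair transition state would give the cis product from the enol ether geometry drawn for A5 (aryloxy cis to the borylmethyl group).
- Against it here: enantioselective phosphoric-acid allylboration is established for intermolecular additions of simple allyl and crotyl boronates. An intramolecular version with an aryloxy-substituted, ester-deactivated boronate has no close model. The short tether may force a boat transition state and change the cis to trans outcome. An uncatalysed background cyclisation would erode the enantiomeric purity. A5 must be geometrically pure.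
- Comparison: on step economy this is the better plan, at about six or seven steps against nine. On mechanism it is equal in that both fix C2 against C3 through a cyclic transition state. On stereochemical certainty the chosen plan is stronger, since its absolute configuration comes from a well-understood ketone reduction and its relative configuration from ring fusion.

Alternative 3: The aryl ether bond O1–C7a is cut. In the forward step Cs2CO3 would deprotonate the syn diol A7, and the C2 alkoxide would displace the fluoride para to the acetyl group to give A6.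
- In its favour: both ring-B centres would come from one asymmetric dihydroxylation of the E-enyne A8. Only the C2 oxygen can close a five-membered ring, since the C3 oxygen would have to form a four-membered one. The fluoride is activated by the acetyl group. No diazo compound and no tin reagent is needed.
- Against it here: the ethynyl group of A6 must become the 2-substituted acrylate. This needs a branch-selective methoxycarbonylation with carbon monoxide (Pd(OAc)2 with a pyridylphosphine) on a propargylic aryl ether, which zerovalent palladium may ionise. The propargylic alkoxide may also isomerise towards an allene under the cyclisation conditions.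
- Comparison: on step count it is equal (about eight). On reliability of stereocontrol and on hazard it is equal or better. On structure it is weaker, because the acrylate carbons are not delivered with the ring-forming step as they are in the chosen plan, and the alkyne-to-acrylate conversion is at least as uncertain as the lactone opening.

Key step: step 5

Assumption: 1, 3, 6, 15, 4-acetamidobenzenesulfonyl azide, 2,4,6-trichlorobenzoyl chloride and both enantiomers of RuCl(TsDPEN)(p-cymene) are taken as purchasable; the configuration at the phosphorus-bearing carbon of 9 is left open because step 6 removes it.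

Step 1
Reactants: 1 5-bromo-1-benzofuran-3(2H)-one
Product: 2 (3S)-5-bromo-2,3-dihydro-1-benzofuran-3-ol
Conditions: RuCl[(R,R)-TsDPEN](p-cymene) (1 mol%), HCO2H/Et3N (5:2), CH2Cl2, rt
Reagents that add atoms: none
Why: Asymmetric transfer hydrogenation of an aryl ketone through the bifunctional six-membered transition state; the (R,R)-catalyst delivers hydride to the face that gives (R)-1-phenylethanol from acetophenone, and because OCH2 outranks the aryl carbon here the same spatial outcome carries the descriptor S at C3. The medium is only weakly acidic, so the benzylic alcohol should not ionise.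

Step 2
Reactants: 2 (3S)-5-bromo-2,3-dihydro-1-benzofuran-3-ol, 3 tributyl(1-ethoxyvinyl)stannane
Product: 5 1-[(3S)-3-hydroxy-2,3-dihydro-1-benzofuran-5-yl]ethanone, via ethoxyvinyl arene 4 (not isolated)
Conditions: 3 (1.2 equiv), Pd(PPh3)4 (5 mol%), toluene, 100 °C; then 0.5 M aq HCl, THF, 0 °C, short contact
Reagents that add atoms: water, O
Why: Stille coupling of the aryl bromide needs no base and tolerates the free alcohol; cold dilute acid hydrolyses the electron-rich enol ether much faster than it ionises the benzylic C3–O bond, so the S centre should be kept.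

Step 3
Reactants: 5 1-[(3S)-3-hydroxy-2,3-dihydro-1-benzofuran-5-yl]ethanone, 6 diethylphosphonoacetic acid
Product: 7 (3S)-5-acetyl-2,3-dihydro-1-benzofuran-3-yl 2-(diethoxyphosphoryl)acetate
Conditions: 6 (1.2 equiv), EDC hydrochloride, DMAP (0.1 equiv), CH2Cl2, 0 °C to rt
Reagents that add atoms: none
Why: Carbodiimide (Steglich-type) esterification acylates the alcohol oxygen, so the C3–O bond and its configuration are untouched.

Step 4
Reactants: 7 (3S)-5-acetyl-2,3-dihydro-1-benzofuran-3-yl 2-(diethoxyphosphoryl)acetate
Product: 8 (3S)-5-acetyl-2,3-dihydro-1-benzofuran-3-yl 2-diazo-2-(diethoxyphosphoryl)acetate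
Conditions: 4-acetamidobenzenesulfonyl azide, DBU, MeCN, 0 °C to rt
Reagents that add atoms: 4-acetamidobenzenesulfonyl azide, CC(=O)Nc1ccc(cc1)S(=O)(=O)N=[N+]=[N-]
Why: Regitz diazo transfer to the methylene group activated by both ester and phosphoryl; the aryl methyl ketone is not acidic enough to compete, and this azide is among the less shock-sensitive sulfonyl azides.

Step 5
Reactants: 8 (3S)-5-acetyl-2,3-dihydro-1-benzofuran-3-yl 2-diazo-2-(diethoxyphosphoryl)acetate
Product: 9 diethyl [(3aR,8bS)-7-acetyl-2-oxo-2,3,3a,8b-tetrahydrofuro[3,2-b][1]benzofuran-3-yl]phosphonate (phosphorus-bearing carbon unassigned)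
Conditions: Rh2(OAc)4 (2 mol%), ClCH2CH2Cl, 80 °C, slow addition of 8 at high dilution
Reagents that add atoms: none
Why: Loss of N2 at Rh2(OAc)4 gives an electrophilic rhodium carbene flanked by the ester and phosphoryl groups, which inserts into the C2–H bond in a concerted, asynchronous three-centre process with hydride-like character, the positive charge developing at C2 being stabilised by the O1 lone pair. The closest known reaction type is the dirhodium-catalysed 1,5 C–H insertion of diazophosphonoacetate esters next to an ether oxygen, which gives alpha-phosphono gamma-lactones. The lactone ring (O–C3, carbonyl carbon, alpha carbon, C2) closes by 1,5-insertion through a five-membered cyclic transition state, and because two five-membered rings sharing the C2–C3 bond can only be cis-fused, the carbene reaches only the C2 hydrogen on the face of the C3 oxygen. C2 is therefore set by substrate control from C3, with retention at the inserting carbon, giving the 2,3-cis arrangement of 17; the phosphorus-bearing carbon forms as a mixture that does not matter because it becomes sp2 in step 6. The selectivity needed is for this C2–H bond over the carbinol C3–H bond (four-membered lactone), over addition to ring A, over ylide formation at O1 and over carbene dimerisation. The five-membered transition state and the ether activation favour C2–H, the acetyl group lowers the electron density of ring A and of O1, the ester oxygen deactivates the geminal C3–H bond, and slow addition at high dilution suppresses bimolecular pathways.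

Step 6
Reactants: 9 diethyl [(3aR,8bS)-7-acetyl-2-oxo-2,3,3a,8b-tetrahydrofuro[3,2-b][1]benzofuran-3-yl]phosphonate
Product: 10 (3aS,8bS)-7-acetyl-3-methylidene-3a,8b-dihydrofuro[3,2-b][1]benzofuran-2(3H)-one
Conditions: 37% aq HCHO (excess), K2CO3, THF, 0 °C to rt
Reagents that add atoms: formaldehyde, C=O
Why: Horner–Wadsworth–Emmons olefination of the alpha-phosphono lactone; the weak carbonate base generates the carbanion only in the presence of a large excess of the most reactive aldehyde, so addition and loss of diethyl phosphate should outrun expulsion of O1. No stereocentre is formed and C2 and C3 are not touched.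

Step 7
Reactants: 10 (3aS,8bS)-7-acetyl-3-methylidene-3a,8b-dihydrofuro[3,2-b][1]benzofuran-2(3H)-one
Product: 13 methyl 2-[(2S,3S)-3-acetoxy-5-acetyl-2,3-dihydro-1-benzofuran-2-yl]prop-2-enoate, via potassium carboxylate 11 (not isolated), via hydroxy methyl ester 12 (not isolated)
Conditions: KOH (1.0 equiv), THF/H2O, 0 °C; evaporate; MeI, DMF, 0 °C to rt; then Ac2O, pyridine, 0 °C to rt
Reagents that add atoms: potassium hydroxide, [K+].[OH-]; iodomethane, CI; acetic anhydride, CC(=O)OC(C)=O
Why: Saponification is irreversible because a carboxylate forms, so hydroxide, unlike methoxide, should open the ring by acyl attack instead of accumulating a conjugate adduct; the carboxylate is then O-alkylated and the freed C3 hydroxyl acetylated before it can re-close the lactone. Only acyl–oxygen and methyl–oxygen bonds are made or broken, so C2 and C3 keep their configuration; a nucleophilic acylation catalyst is left out because the acrylate with its allylic aryloxy group is an SN2′ electrophile.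

Step 8
Reactants: 13 methyl 2-[(2S,3S)-3-acetoxy-5-acetyl-2,3-dihydro-1-benzofuran-2-yl]prop-2-enoate
Product: 14 methyl 2-[(2S,3S)-3-acetoxy-5-[(1S)-1-hydroxyethyl]-2,3-dihydro-1-benzofuran-2-yl]prop-2-enoate
Conditions: RuCl[(S,S)-TsDPEN](p-cymene) (2 mol%), HCO2H/Et3N (5:2), CH2Cl2, rt
Reagents that add atoms: none
Why: Asymmetric transfer hydrogenation of the aryl methyl ketone; the (S,S)-catalyst gives the (S)-1-arylethanol sense as with acetophenone, under catalyst control independent of the remote ring-B centres. The ruthenium hydride reduces C=O through the bifunctional pathway and should leave the acrylate, the methyl ester and the acetate alone.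

Step 9
Reactants: 14 methyl 2-[(2S,3S)-3-acetoxy-5-[(1S)-1-hydroxyethyl]-2,3-dihydro-1-benzofuran-2-yl]prop-2-enoate, 15 angelic acid ((2Z)-2-methylbut-2-enoic acid)
Product: 17 methyl 2-[(2S,3S)-3-acetoxy-5-[(1S)-1-{[(2Z)-2-methylbut-2-enoyl]oxy}ethyl]-2,3-dihydro-1-benzofuran-2-yl]prop-2-enoate, via mixed anhydride 16 (not isolated)
Conditions: 15, 2,4,6-trichlorobenzoyl chloride, Et3N, toluene, rt; then 14, 70 °C
Reagents that add atoms: none
Why: Yamaguchi esterification: the preformed mixed anhydride transfers the less hindered angeloyl group to the secondary alcohol on warming without a nucleophilic catalyst, conditions known to preserve the Z geometry of angelates. The carbinol C–O bond is not broken, so the S configuration is retained.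

Compound list

1 | 5-bromo-1-benzofuran-3(2H)-one | O=C1COc2ccc(Br)cc12 | starting material
2 | (3S)-5-bromo-2,3-dihydro-1-benzofuran-3-ol | C1Oc2ccc(Br)cc2[C@@H]1O | intermediate
3 | tributyl(1-ethoxyvinyl)stannane | CCCC[Sn](CCCC)(CCCC)C(=C)OCC | starting material
4 | (3S)-5-(1-ethoxyethenyl)-2,3-dihydro-1-benzofuran-3-ol | C1Oc2ccc(C(=C)OCC)cc2[C@@H]1O | intermediate
5 | 1-[(3S)-3-hydroxy-2,3-dihydro-1-benzofuran-5-yl]ethanone | C1Oc2ccc(C(C)=O)cc2[C@@H]1O | intermediate
6 | diethylphosphonoacetic acid | CCOP(=O)(CC(=O)O)OCC | starting material
7 | (3S)-5-acetyl-2,3-dihydro-1-benzofuran-3-yl 2-(diethoxyphosphoryl)acetate | C1Oc2ccc(C(C)=O)cc2[C@@H]1OC(=O)CP(=O)(OCC)OCC | intermediate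
8 | (3S)-5-acetyl-2,3-dihydro-1-benzofuran-3-yl 2-diazo-2-(diethoxyphosphoryl)acetate | C1Oc2ccc(C(C)=O)cc2[C@@H]1OC(=O)C(=[N+]=[N-])P(=O)(OCC)OCC | intermediate
9 | diethyl [(3aR,8bS)-7-acetyl-2-oxo-2,3,3a,8b-tetrahydrofuro[3,2-b][1]benzofuran-3-yl]phosphonate (phosphorus-bearing carbon unassigned) | O=C3C(P(=O)(OCC)OCC)[C@@H]1Oc2ccc(C(C)=O)cc2[C@@H]1O3 | intermediate
10 | (3aS,8bS)-7-acetyl-3-methylidene-3a,8b-dihydrofuro[3,2-b][1]benzofuran-2(3H)-one | O=C3C(=C)[C@@H]1Oc2ccc(C(C)=O)cc2[C@@H]1O3 | intermediate
11 | potassium 2-[(2S,3S)-5-acetyl-3-hydroxy-2,3-dihydro-1-benzofuran-2-yl]prop-2-enoate | C=C(C(=O)[O-])[C@@H]1Oc2ccc(C(C)=O)cc2[C@@H]1O.[K+] | intermediate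
12 | methyl 2-[(2S,3S)-5-acetyl-3-hydroxy-2,3-dihydro-1-benzofuran-2-yl]prop-2-enoate | C=C(C(=O)OC)[C@@H]1Oc2ccc(C(C)=O)cc2[C@@H]1O | intermediate
13 | methyl 2-[(2S,3S)-3-acetoxy-5-acetyl-2,3-dihydro-1-benzofuran-2-yl]prop-2-enoate | C=C(C(=O)OC)[C@@H]1Oc2ccc(C(C)=O)cc2[C@@H]1OC(C)=O | intermediate
14 | methyl 2-[(2S,3S)-3-acetoxy-5-[(1S)-1-hydroxyethyl]-2,3-dihydro-1-benzofuran-2-yl]prop-2-enoate | C=C(C(=O)OC)[C@@H]1Oc2ccc([C@H](C)O)cc2[C@@H]1OC(C)=O | intermediate
15 | angelic acid, (2Z)-2-methylbut-2-enoic acid | C/C=C(/C)C(=O)O | starting material
16 | (2Z)-2-methylbut-2-enoic 2,4,6-trichlorobenzoic anhydride | C/C=C(/C)C(=O)OC(=O)c1c(Cl)cc(Cl)cc1Cl | intermediate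
17 | methyl 2-[(2S,3S)-3-acetoxy-5-[(1S)-1-{[(2Z)-2-methylbut-2-enoyl]oxy}ethyl]-2,3-dihydro-1-benzofuran-2-yl]prop-2-enoate | C=C(C(=O)OC)[C@@H]1Oc2ccc([C@H](C)OC(=O)/C(C)=C\C)cc2[C@@H]1OC(C)=O | target

Total step count: 9. Longest linear sequence: 9 steps, from 1 to 17.

Steps least certain to work

Step 5 (key step). The carbene may be diverted into insertion at the carbinol C3–H bond, into ylide formation at O1 or into dimerisation. The ester must leave its preferred conformation to reach the C2–H bond, and a carbene bearing two acceptors is highly electrophilic and correspondingly unselective. The fallback changes the carbene precursor and the methylenation chemistry; it sets out from 5 and returns at 10.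
- 5 would be acetoacetylated with 2,2,6-trimethyl-4H-1,3-dioxin-4-one in hot toluene to give (3S)-5-acetyl-2,3-dihydro-1-benzofuran-3-yl 3-oxobutanoate F1.
- Diazo transfer (4-acetamidobenzenesulfonyl azide, Et3N, MeCN) would give (3S)-5-acetyl-2,3-dihydro-1-benzofuran-3-yl 2-diazo-3-oxobutanoate F2.
- Rh2(OAc)4 would be expected to close the smaller acetyl-substituted carbene onto C2–H, giving (3aS,8bS)-3,7-diacetyl-3a,8b-dihydrofuro[3,2-b][1]benzofuran-2(3H)-one F3.
- Deacetylative methylenation of F3 with aqueous formaldehyde and K2CO3 should then give 10.

Step 6. The phosphonate carbanion may expel the ring-B aryloxide by beta-elimination, opening ring B and putting the C3 configuration at risk while the ring is open. The para acetyl group makes that aryloxide a good leaving group. Hydroxymethylation of the acetyl group by formaldehyde is a lesser risk. The fallback reorders the end game so that ring A no longer carries the ketone when the carbanion is formed; it sets out from 9 and returns at 17.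
- 9 would be reduced with RuCl[(S,S)-TsDPEN](p-cymene) and HCO2H/Et3N to diethyl [(3aR,8bS)-7-[(1S)-1-hydroxyethyl]-2-oxo-2,3,3a,8b-tetrahydrofuro[3,2-b][1]benzofuran-3-yl]phosphonate F4.
- F4 would be acylated with 16 as in step 9 to give (1S)-1-[(3aR,8bS)-3-(diethoxyphosphoryl)-2-oxo-2,3,3a,8b-tetrahydrofuro[3,2-b][1]benzofuran-7-yl]ethyl (2Z)-2-methylbut-2-enoate F5.
- Methylenation as in step 6 would give (1S)-1-[(3aS,8bS)-3-methylidene-2-oxo-2,3,3a,8b-tetrahydrofuro[3,2-b][1]benzofuran-7-yl]ethyl (2Z)-2-methylbut-2-enoate F6.
- The sequence of step 7 (one equivalent of KOH at 0 °C, which a hindered angelate should outlast) would pass through potassium 2-[(2S,3S)-3-hydroxy-5-[(1S)-1-{[(2Z)-2-methylbut-2-enoyl]oxy}ethyl]-2,3-dihydro-1-benzofuran-2-yl]prop-2-enoate F7 and methyl 2-[(2S,3S)-3-hydroxy-5-[(1S)-1-{[(2Z)-2-methylbut-2-enoyl]oxy}ethyl]-2,3-dihydro-1-benzofuran-2-yl]prop-2-enoate F8, and acetylation of F8 gives 17.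

Step 7. Hydroxide may add to the methylene group, and the resulting enolate would expel O1. Alternatively the hydroxy ester may re-close to the lactone before it is acetylated, since the five-membered lactone is the thermodynamic sink. The fallback masks the methylene group during the opening; it sets out from 10 and returns at 13.
- Benzeneselenol (from PhSeSePh and NaBH4 in EtOH, buffered with AcOH) would add to 10 to give (3aS,8bS)-7-acetyl-3-[(phenylselanyl)methyl]-3a,8b-dihydrofuro[3,2-b][1]benzofuran-2(3H)-one F9.
- The KOH, MeI and Ac2O sequence would then run without a Michael acceptor, through potassium 2-[(2S,3S)-5-acetyl-3-hydroxy-2,3-dihydro-1-benzofuran-2-yl]-3-(phenylselanyl)propanoate F10 and methyl 2-[(2S,3S)-5-acetyl-3-hydroxy-2,3-dihydro-1-benzofuran-2-yl]-3-(phenylselanyl)propanoate F11, to methyl 2-[(2S,3S)-3-acetoxy-5-acetyl-2,3-dihydro-1-benzofuran-2-yl]-3-(phenylselanyl)propanoate F12.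
- Oxidation of F12 with NaIO4 and syn elimination of the selenoxide at room temperature should restore the methylene group and give 13.

Step 9. The angeloyl group may isomerise from Z to E while it is activated, and prolonged heating with amine may eliminate acetic acid across C2–C3. The fallback builds the Z-alkene on the ester instead of transferring it; it sets out from 14 and returns at 17.
- 14 would be esterified by carbodiimide coupling with 2-[bis(2,2,2-trifluoroethoxy)phosphoryl]propanoic acid to give (1S)-1-[(2S,3S)-3-acetoxy-2-(3-methoxy-3-oxoprop-1-en-2-yl)-2,3-dihydro-1-benzofuran-5-yl]ethyl 2-[bis(2,2,2-trifluoroethoxy)phosphoryl]propanoate F13.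
- Z-selective Still–Gennari olefination of F13 with acetaldehyde (KN(SiMe3)2, 18-crown-6, THF, −78 °C) should give 17.

## Further compounds

F1 | step 5 | (3S)-5-acetyl-2,3-dihydro-1-benzofuran-3-yl 3-oxobutanoate | C1Oc2ccc(C(C)=O)cc2[C@@H]1OC(=O)CC(C)=O
F2 | step 5 | (3S)-5-acetyl-2,3-dihydro-1-benzofuran-3-yl 2-diazo-3-oxobutanoate | C1Oc2ccc(C(C)=O)cc2[C@@H]1OC(=O)C(=[N+]=[N-])C(C)=O
F3 | step 5 | (3aS,8bS)-3,7-diacetyl-3a,8b-dihydrofuro[3,2-b][1]benzofuran-2(3H)-one (C3 unassigned) | O=C3C(C(C)=O)[C@@H]1Oc2ccc(C(C)=O)cc2[C@@H]1O3
F4 | step 6 | diethyl [(3aR,8bS)-7-[(1S)-1-hydroxyethyl]-2-oxo-2,3,3a,8b-tetrahydrofuro[3,2-b][1]benzofuran-3-yl]phosphonate (C3 unassigned) | O=C3C(P(=O)(OCC)OCC)[C@@H]1Oc2ccc([C@H](C)O)cc2[C@@H]1O3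
F5 | step 6 | (1S)-1-[(3aR,8bS)-3-(diethoxyphosphoryl)-2-oxo-2,3,3a,8b-tetrahydrofuro[3,2-b][1]benzofuran-7-yl]ethyl (2Z)-2-methylbut-2-enoate (C3 unassigned) | O=C3C(P(=O)(OCC)OCC)[C@@H]1Oc2ccc([C@H](C)OC(=O)/C(C)=C\C)cc2[C@@H]1O3
F6 | step 6 | (1S)-1-[(3aS,8bS)-3-methylidene-2-oxo-2,3,3a,8b-tetrahydrofuro[3,2-b][1]benzofuran-7-yl]ethyl (2Z)-2-methylbut-2-enoate | O=C3C(=C)[C@@H]1Oc2ccc([C@H](C)OC(=O)/C(C)=C\C)cc2[C@@H]1O3
F7 | step 6 | potassium 2-[(2S,3S)-3-hydroxy-5-[(1S)-1-{[(2Z)-2-methylbut-2-enoyl]oxy}ethyl]-2,3-dihydro-1-benzofuran-2-yl]prop-2-enoate | C=C(C(=O)[O-])[C@@H]1Oc2ccc([C@H](C)OC(=O)/C(C)=C\C)cc2[C@@H]1O.[K+]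
F8 | step 6 | methyl 2-[(2S,3S)-3-hydroxy-5-[(1S)-1-{[(2Z)-2-methylbut-2-enoyl]oxy}ethyl]-2,3-dihydro-1-benzofuran-2-yl]prop-2-enoate | C=C(C(=O)OC)[C@@H]1Oc2ccc([C@H](C)OC(=O)/C(C)=C\C)cc2[C@@H]1O
F9 | step 7 | (3aS,8bS)-7-acetyl-3-[(phenylselanyl)methyl]-3a,8b-dihydrofuro[3,2-b][1]benzofuran-2(3H)-one (C3 unassigned) | O=C3C(C[Se]c4ccccc4)[C@@H]1Oc2ccc(C(C)=O)cc2[C@@H]1O3
F10 | step 7 | potassium 2-[(2S,3S)-5-acetyl-3-hydroxy-2,3-dihydro-1-benzofuran-2-yl]-3-(phenylselanyl)propanoate (C2 of the propanoate unassigned) | O=C([O-])C(C[Se]c3ccccc3)[C@@H]1Oc2ccc(C(C)=O)cc2[C@@H]1O.[K+]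
F11 | step 7 | methyl 2-[(2S,3S)-5-acetyl-3-hydroxy-2,3-dihydro-1-benzofuran-2-yl]-3-(phenylselanyl)propanoate (C2 of the propanoate unassigned) | COC(=O)C(C[Se]c3ccccc3)[C@@H]1Oc2ccc(C(C)=O)cc2[C@@H]1O
F12 | step 7 | methyl 2-[(2S,3S)-3-acetoxy-5-acetyl-2,3-dihydro-1-benzofuran-2-yl]-3-(phenylselanyl)propanoate (C2 of the propanoate unassigned) | COC(=O)C(C[Se]c3ccccc3)[C@@H]1Oc2ccc(C(C)=O)cc2[C@@H]1OC(C)=O
F13 | step 9 | (1S)-1-[(2S,3S)-3-acetoxy-2-(3-methoxy-3-oxoprop-1-en-2-yl)-2,3-dihydro-1-benzofuran-5-yl]ethyl 2-[bis(2,2,2-trifluoroethoxy)phosphoryl]propanoate (phosphorus-bearing carbon unassigned) | C=C(C(=O)OC)[C@@H]1Oc2ccc([C@H](C)OC(=O)C(C)P(=O)(OCC(F)(F)F)OCC(F)(F)F)cc2[C@@H]1OC(C)=O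
A1 | alternative 1 | (2S,3S)-5-acetyl-2-[3-(tert-butyldimethylsilyloxy)prop-1-en-2-yl]-7-(trimethylsilyl)-2,3-dihydro-1-benzofuran-3-yl acetate | C=C(CO[Si](C)(C)C(C)(C)C)[C@@H]1Oc2c([Si](C)(C)C)cc(C(C)=O)cc2[C@@H]1OC(C)=O
A2 | alternative 1 | (3S,4S)-2-[(tert-butyldimethylsilyloxy)methyl]-3-[(trimethylsilyl)ethynyloxy]hex-1-en-5-yn-4-yl acetate | C=C(CO[Si](C)(C)C(C)(C)C)[C@H](OC#C[Si](C)(C)C)[C@@H](OC(C)=O)C#C
A3 | alternative 1 | but-3-yn-2-one | CC(=O)C#C
A4 | alternative 2 | methyl 2-[(2S,3S)-5-acetyl-3-hydroxy-2,3-dihydro-1-benzofuran-2-yl]prop-2-enoate | C=C(C(=O)OC)[C@@H]1Oc2ccc(C(C)=O)cc2[C@@H]1O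
A5 | alternative 2 | methyl (2E)-3-(4-acetyl-2-formylphenoxy)-2-[(4,4,5,5-tetramethyl-1,3,2-dioxaborolan-2-yl)methyl]prop-2-enoate | COC(=O)/C(CB1OC(C)(C)C(C)(C)O1)=C/Oc1ccc(C(C)=O)cc1C=O
A6 | alternative 3 | 1-[(2S,3S)-2-ethynyl-3-hydroxy-2,3-dihydro-1-benzofuran-5-yl]ethanone | C#C[C@@H]1Oc2ccc(C(C)=O)cc2[C@@H]1O
A7 | alternative 3 | 1-{3-[(1S,2S)-1,2-dihydroxybut-3-yn-1-yl]-4-fluorophenyl}ethanone | C#C[C@H](O)[C@@H](O)c1cc(C(C)=O)ccc1F
A8 | alternative 3 | 1-{3-[(1E)-but-1-en-3-yn-1-yl]-4-fluorophenyl}ethanone | C#C/C=C/c1cc(C(C)=O)ccc1F
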